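| flask | substrate | reagent in the second phase | remark | time | volume of the second phase over the first |
|---|---|---|---|---|---|
| Sunday's | 1.5 M | 2.09 M | run made earlier |  |  |
| flask | 2.2 M | 2.09 M |  | 10 d | 1.0 |

- Sunday's (time / d: target / %, substrate / %): 0.500: 0, 99.8; 1.67: 0.6, 98.9; 3.00: 1.4, 98.0; 4.00: 1.7, 97.1; 6.00: 2.5, 95.7

(standard deviation of a reading: 0.3 percentage points)

- in the second phase: reagent in the second phase; everything else is in the first
- charges count per volume of the first phase; a concentration in a rate is the amount of a species over the volume of its own phase; every rate counts per litre of the first phase
- the earlier runs hold the two phases in the same ratio of volumes as the flask asked about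

- oak: doubling the transfer coefficient of the reagent in the second phase, all else as stated
- larch: doubling the amount of reagent in the second phase, all else as stated

- amount of target at 10 d, in percent of the substrate charged
- the change that raises the amount of target at 10 d, in percent of the substrate charged most ("none" if none brings more than 2 percentage points) (oak / larch / none)
- amount of target at 10 d, in percent of the substrate charged, after larch

- Amounts first: Sunday's run, charged at 1.5 M, holds 2.5% of its substrate as target at 6.00 d, so it made 0.00417 /d of its charge per day, the daily share, and it lost 0.00717 /d of its substrate per day.
- Loose bracket for the flask: from above, Sunday's substrate loss kept up for 10 d and all read as target gives 7.17%; from below, Sunday's target at 6.00 d spread over the larger charge gives 1.70%.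
- Tightened: if the reaction is first order in substrate, the daily share stays and gives 4.17%. If the absolute rate stays, the share falls by 0.166 in powers of ten and gives 2.84%. Each of these bounds is the reading at 6.00 d scaled up, so the scatter of 0.3 percentage points scales with it, to 0.5 points on the upper bound and 0.34 points on the lower.
- If the share follows the reagent, larch doubles the bracket to 5.68% to 8.34%, and even the lower bound's gain exceeds the margin.
- The forecast, 3.7%, lies inside the bracket, between two cases, one where “the percentage rate holds”; it names larch, with 7.2%.
- The flask gives 4.09%, below the upper bound; larch gives 7.95%, gaining 3.9 points against 1 point for oak.

    reagent in the reaction phase ⇌ reagent in the second phase, rate k1*([reagent in the reaction phase] - [reagent in the second phase]/K1) per volume of the first phase (partition coefficient = 27.0, kL = 0.0260 /h)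
    substrate + reagent in the reaction phase → target (k = 0.00760 /M/h)
    target ⇌ isomer of the product (K = 0.940, k = 0.0190 /h)

- The flask's own daily share to 10 d is 0.00409 /d, close to Sunday's. The neighbour charged at 1.3 M has a bracket of 4.17% to 4.81% and gives 4.77%, at the upper end. The flask has not come to rest at 10 d: 93% of its substrate remains. By 100 d its daily share averages 0.00248 /d, target has risen by 21 points to 24.8%, and substrate still stands at 52.1%.

All runs stem from a simulated flask with made-up constants, noise included.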